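**Retrosynthetic overview**

1. Target 19 ⇐ pentabenzyl ether 18 by global hydrogenolysis; all four benzene rings are bought.
2. Oxolane of 18 ⇐ aryl cyclopropyl ketone 14 + aldehyde 15, cutting O1–C5 and C2–C3: the three-membered carbocycle (future C3–C4–C5) is enlarged by the two atoms O1 and C2 in a Lewis-acid (3+2) ring expansion. Enabling feature: C5 is benzylic to the 2,4-dioxygenated benzene ring (cation-stabilising), C3 is alpha to the aroyl carbonyl (enolate-stabilising), and the two are 1,3-related across C4. C3–C4–C5 is therefore a latent 1,3-zwitterion that can be stored as a donor–acceptor cyclopropane, and O1–C2 is the carbonyl group of a 4-oxygenated benzaldehyde.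
3. 14 ⇐ cyclopropylmethanol 9 (oxidation, aryllithium addition, oxidation). 9 ⇐ cinnamyl-type alcohol 4 + gem-diiodide 7 by dioxaborolane-controlled Simmons–Smith cyclopropanation. This is the only operation that introduces absolute configuration; it fixes the benzyl-bearing carbon (C4 of the target), from which C2, C3 and C5 are relayed in the key step.
4. Ring order: cyclopropane (step 4), then oxolane (step 8).

Key step: step 8

Assumption: 1, 5, 11 and 15 are bought as such.
Assumption: in the dioxaborolane-controlled cyclopropanation the substituent of the zinc carbenoid is delivered anti to the CH2OH arm, as expected for alkyl-substituted carbenoids; if it were delivered syn, the (4S,5S)-ligand would give the same configuration at the benzyl-bearing carbon.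

**Route**

Step 1
Reactants: 1 2,4-bis(benzyloxy)benzaldehyde; 2 triethyl phosphonoacetate
Product: 3 ethyl (E)-3-[2,4-bis(benzyloxy)phenyl]prop-2-enoate
Conditions: NaH, THF, 0 °C → rt
Reagents that add atoms: none
Why: Horner–Wadsworth–Emmons olefination of an aryl aldehyde with a stabilised phosphonate anion should give the (E)-enoate, and no stereocentre is formed.

Step 2
Reactants: 3 ethyl (E)-3-[2,4-bis(benzyloxy)phenyl]prop-2-enoate
Product: 4 (E)-3-[2,4-bis(benzyloxy)phenyl]prop-2-en-1-ol
Conditions: i-Bu2AlH (2.5 equiv), CH2Cl2, −78 °C; aq. potassium sodium tartrate work-up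
Reagents that add atoms: none
Why: 1,2-reduction of the enoate by i-Bu2AlH at low temperature should give the (E)-allylic alcohol without touching the alkene geometry or the benzyl ethers.

Step 3
Reactants: 5 4-(benzyloxy)benzyl bromide; 6 diiodomethane
Product: 7 1-(benzyloxy)-4-(2,2-diiodoethyl)benzene
Conditions: NaN(SiMe3)2 (1.0 equiv), THF/Et2O, −78 °C, dark; then 5, −78 °C → rt
Reagents that add atoms: none
Why: SN2 alkylation of the diiodomethyl anion by a reactive benzylic bromide (gem-diiodide synthesis) should work, with one equivalent of base at −78 °C keeping the product from E2 loss of HI.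

Step 4
Reactants: 4 (E)-3-[2,4-bis(benzyloxy)phenyl]prop-2-en-1-ol; 7 1-(benzyloxy)-4-(2,2-diiodoethyl)benzene
Product: 9 [(1S,2R,3S)-2-[4-(benzyloxy)benzyl]-3-[2,4-bis(benzyloxy)phenyl]cyclopropyl]methanol, via zinc carbenoid 8 (not isolated)
Conditions: Et2Zn (2.2 equiv), 7 (4.4 equiv), CH2Cl2, −10 °C; then 4 premixed with (4R,5R)-2-butyl-N,N,N',N'-tetramethyl-1,3,2-dioxaborolane-4,5-dicarboxamide (1.2 equiv), −10 °C → rt; aq. NaOH work-up
Reagents that add atoms: none
Why: In this hydroxyl-directed asymmetric Simmons–Smith cyclopropanation with a substituted zinc carbenoid, the allylic alkoxide bound to the chiral dioxaborolane should deliver 8 to one face of the (E)-alkene (fixing C1 and C3 with aryl and CH2OH trans) and place the carbenoid substituent anti to the carbinol arm, which fixes C2, the carbon that becomes C4 of the target; the syn diastereomer, which would carry the opposite C2, is removed by chromatography.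

Step 5
Reactants: 9 [(1S,2R,3S)-2-[4-(benzyloxy)benzyl]-3-[2,4-bis(benzyloxy)phenyl]cyclopropyl]methanol
Product: 10 (1S,2R,3S)-2-[4-(benzyloxy)benzyl]-3-[2,4-bis(benzyloxy)phenyl]cyclopropane-1-carbaldehyde
Conditions: Dess–Martin periodinane, pyridine, CH2Cl2, 0 °C → rt
Reagents that add atoms: none
Why: Dess–Martin oxidation under pyridine buffer should give the aldehyde without acid that could open the electron-rich arylcyclopropane, and the formyl group already sits trans to both ring neighbours, so no epimerisation is expected.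

Step 6
Reactants: 11 1-bromo-2,4-bis(benzyloxy)benzene; 10 (1S,2R,3S)-2-[4-(benzyloxy)benzyl]-3-[2,4-bis(benzyloxy)phenyl]cyclopropane-1-carbaldehyde
Product: 13 [2,4-bis(benzyloxy)phenyl][(1S,2R,3S)-2-[4-(benzyloxy)benzyl]-3-[2,4-bis(benzyloxy)phenyl]cyclopropyl]methanol (both carbinol epimers), via aryllithium 12 (not isolated)
Conditions: 11, n-BuLi, THF, −78 °C; then 10, −78 °C; then H2O
Reagents that add atoms: none
Why: Bromine–lithium exchange followed by 1,2-addition of the aryllithium to the aldehyde should be clean, and the new carbinol centre, formed unselectively, is removed in step 7.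

Step 7
Reactants: 13 [2,4-bis(benzyloxy)phenyl][(1S,2R,3S)-2-[4-(benzyloxy)benzyl]-3-[2,4-bis(benzyloxy)phenyl]cyclopropyl]methanol
Product: 14 [2,4-bis(benzyloxy)phenyl][(1S,2R,3S)-2-[4-(benzyloxy)benzyl]-3-[2,4-bis(benzyloxy)phenyl]cyclopropyl]methanone
Conditions: Dess–Martin periodinane, pyridine, CH2Cl2, 0 °C → rt
Reagents that add atoms: none
Why: Dess–Martin oxidation of the secondary benzylic carbinol to the aryl ketone should create the donor–acceptor cyclopropane, with the aroyl group remaining trans to both ring neighbours.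

Step 8
Reactants: 14 [2,4-bis(benzyloxy)phenyl][(1S,2R,3S)-2-[4-(benzyloxy)benzyl]-3-[2,4-bis(benzyloxy)phenyl]cyclopropyl]methanone; 15 4-(benzyloxy)benzaldehyde
Product: 18 [2,4-bis(benzyloxy)phenyl][(2S,3S,4S,5S)-4-[4-(benzyloxy)benzyl]-5-[2,4-bis(benzyloxy)phenyl]-2-[4-(benzyloxy)phenyl]oxolan-3-yl]methanone, via ring-opened zwitterion 16 (not isolated), via oxocarbenium enolate 17 (not isolated)
Conditions: 15 (3 equiv), Sc(OTf)3 (10 mol %), 4 Å molecular sieves, CH2Cl2, 0 °C → rt, held until the diastereomers have converged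
Reagents that add atoms: none
Why: Sc(OTf)3, bound in two-point fashion to the ketone oxygen and the ortho benzyloxy group, should heterolyse the C1–C3 cyclopropane bond between acceptor and donor carbon to zwitterion 16 (scandium enolate and 2,4-bis(benzyloxy)benzylic cation), the aldehyde oxygen of 15 captures the cation to give oxocarbenium 17, and the enolate carbon closes onto the oxocarbenium carbon. The closest known reaction type is the Lewis acid-catalysed (3+2) annulation of donor–acceptor cyclopropanes with aldehydes to tetrahydrofurans, which is known also for singly carbonyl-activated cyclopropanes with strong donors. The oxolane closes by C2–C3 bond formation in a 5-(enolexo)-endo-trig aldol-type attack after O1–C5 has formed, so the three-membered ring is enlarged by the two atoms of the C=O group. C5 is set anti to the C4 benzyl group (invertive capture of the cis-configured donor carbon, or capture of the planar cation on the face away from benzyl), C2 is set in the aldol closure, and C3 is an enolisable centre that should settle trans to both neighbours. The step needs the all-trans array relative to C4 and needs bimolecular capture to beat unimolecular collapse of 16; excess 15 serves the second, and the first is served because the 2,4-dioxygenated aryl group keeps C5–O1 heterolysis and the retro-aldol reversible under the Lewis acid, so C2, C3 and C5 can correct themselves to the isomer with no cis-vicinal pair. C4 alone cannot exchange and carries the absolute configuration from 14 into 18.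

Step 9
Reactants: 18 [2,4-bis(benzyloxy)phenyl][(2S,3S,4S,5S)-4-[4-(benzyloxy)benzyl]-5-[2,4-bis(benzyloxy)phenyl]-2-[4-(benzyloxy)phenyl]oxolan-3-yl]methanone
Product: 19 (2,4-dihydroxyphenyl)[(2S,3S,4S,5S)-5-(2,4-dihydroxyphenyl)-4-(4-hydroxybenzyl)-2-(4-hydroxyphenyl)oxolan-3-yl]methanone
Conditions: H2 (1 atm), 10% Pd/C, EtOAc/MeOH, rt
Reagents that add atoms: none
Why: Hydrogenolysis of the five aryl benzyl ethers over Pd/C should be faster at the primary O–CH2Ph bonds than at the secondary ring C–O bonds or the electron-rich aryl ketone, and no stereocentre is touched.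

**Compound list**

1 | 2,4-bis(benzyloxy)benzaldehyde | O=Cc1ccc(OCc2ccccc2)cc1OCc1ccccc1 | starting material
2 | triethyl phosphonoacetate | CCOC(=O)CP(=O)(OCC)OCC | starting material
3 | ethyl (E)-3-[2,4-bis(benzyloxy)phenyl]prop-2-enoate | CCOC(=O)/C=C/c1ccc(OCc2ccccc2)cc1OCc1ccccc1 | intermediate
4 | (E)-3-[2,4-bis(benzyloxy)phenyl]prop-2-en-1-ol | OC/C=C/c1ccc(OCc2ccccc2)cc1OCc1ccccc1 | intermediate
5 | 4-(benzyloxy)benzyl bromide | BrCc1ccc(OCc2ccccc2)cc1 | starting material
6 | diiodomethane | ICI | starting material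
7 | 1-(benzyloxy)-4-(2,2-diiodoethyl)benzene | IC(I)Cc1ccc(OCc2ccccc2)cc1 | intermediate
8 | bis[2-(4-benzyloxyphenyl)-1-iodoethyl]zinc (zinc carbenoid, not isolated) | IC(Cc1ccc(OCc2ccccc2)cc1)[Zn]C(I)Cc1ccc(OCc2ccccc2)cc1 | intermediate
9 | [(1S,2R,3S)-2-[4-(benzyloxy)benzyl]-3-[2,4-bis(benzyloxy)phenyl]cyclopropyl]methanol | OC[C@H]1[C@H](Cc2ccc(OCc3ccccc3)cc2)[C@@H]1c1ccc(OCc2ccccc2)cc1OCc1ccccc1 | intermediate
10 | (1S,2R,3S)-2-[4-(benzyloxy)benzyl]-3-[2,4-bis(benzyloxy)phenyl]cyclopropane-1-carbaldehyde | O=C[C@H]1[C@H](Cc2ccc(OCc3ccccc3)cc2)[C@@H]1c1ccc(OCc2ccccc2)cc1OCc1ccccc1 | intermediate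
11 | 1-bromo-2,4-bis(benzyloxy)benzene | Brc1ccc(OCc2ccccc2)cc1OCc1ccccc1 | starting material
12 | 2,4-bis(benzyloxy)phenyllithium (not isolated) | [Li]c1ccc(OCc2ccccc2)cc1OCc1ccccc1 | intermediate
13 | [2,4-bis(benzyloxy)phenyl][(1S,2R,3S)-2-[4-(benzyloxy)benzyl]-3-[2,4-bis(benzyloxy)phenyl]cyclopropyl]methanol, both carbinol epimers | OC(c1ccc(OCc2ccccc2)cc1OCc1ccccc1)[C@H]1[C@H](Cc2ccc(OCc3ccccc3)cc2)[C@@H]1c1ccc(OCc2ccccc2)cc1OCc1ccccc1 | intermediate
14 | [2,4-bis(benzyloxy)phenyl][(1S,2R,3S)-2-[4-(benzyloxy)benzyl]-3-[2,4-bis(benzyloxy)phenyl]cyclopropyl]methanone | O=C(c1ccc(OCc2ccccc2)cc1OCc1ccccc1)[C@H]1[C@H](Cc2ccc(OCc3ccccc3)cc2)[C@@H]1c1ccc(OCc2ccccc2)cc1OCc1ccccc1 | intermediate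
15 | 4-(benzyloxy)benzaldehyde | O=Cc1ccc(OCc2ccccc2)cc1 | starting material
16 | ring-opened 1,3-zwitterion (enolate and benzylic cation, benzyl-bearing centre intact, not isolated) | [O-]C(=C[C@H](Cc1ccc(OCc2ccccc2)cc1)[CH+]c1ccc(OCc2ccccc2)cc1OCc1ccccc1)c1ccc(OCc2ccccc2)cc1OCc1ccccc1 | intermediate
17 | oxocarbenium enolate from 16 and 15 (not isolated) | [O-]C(=C[C@H](Cc1ccc(OCc2ccccc2)cc1)[C@@H](c1ccc(OCc2ccccc2)cc1OCc1ccccc1)[O+]=Cc1ccc(OCc2ccccc2)cc1)c1ccc(OCc2ccccc2)cc1OCc1ccccc1 | intermediate
18 | [2,4-bis(benzyloxy)phenyl][(2S,3S,4S,5S)-4-[4-(benzyloxy)benzyl]-5-[2,4-bis(benzyloxy)phenyl]-2-[4-(benzyloxy)phenyl]oxolan-3-yl]methanone | O=C(c1ccc(OCc2ccccc2)cc1OCc1ccccc1)[C@H]1[C@H](Cc2ccc(OCc3ccccc3)cc2)[C@@H](c2ccc(OCc3ccccc3)cc2OCc2ccccc2)O[C@@H]1c1ccc(OCc2ccccc2)cc1 | intermediate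
19 | (2,4-dihydroxyphenyl)[(2S,3S,4S,5S)-5-(2,4-dihydroxyphenyl)-4-(4-hydroxybenzyl)-2-(4-hydroxyphenyl)oxolan-3-yl]methanone | O=C(c1ccc(O)cc1O)[C@H]1[C@H](Cc2ccc(O)cc2)[C@@H](c2ccc(O)cc2O)O[C@@H]1c1ccc(O)cc1 | target

**Step count**

Total step count: 9. Longest linear sequence: 8 (steps 1, 2, 4, 5, 6, 7, 8, 9).

**Steps most likely to fail**

Step 8. Unimolecular collapse of the ring-opened zwitterion (Cloke–Wilson ring enlargement to the 2,3-dihydrofuran, or proton loss from the benzylic cation) may outrun bimolecular capture by the aldehyde, and equilibration at C2 may stall short of the all-trans isomer. The fallback sets out from 14 and 15 and separates the events. Iodide-triggered homo-conjugate opening of the cyclopropyl ketone with TiCl4/n-Bu4NI in CH2Cl2 at −78 °C caps the donor carbon as a benzylic iodide and gives the titanium enolate, which adds to 15 in an aldol reaction to give the iodo aldol F1. K2CO3 in MeCN then closes the oxolane by intramolecular O-alkylation at the benzylic iodide, anti to the benzyl group, and a catalytic amount of DBU settles the enolisable C3. The fallback comes back to the route at 18.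

Step 4. A 1,2-hydride or aryl shift within the beta-aryl-substituted zinc carbenoid may consume it before transfer, and leakage into the syn delivery mode would erode the configuration at the one centre that survives step 8. The fallback sets out from 4 and avoids this carbenoid.
- The gem-dizinc carbenoid from CHI3 and Et2Zn, under control of the (4S,5S)-dioxaborolane, should give the cis-fused cyclopropyl borinate F2 by zinc-to-boron exchange.
- Suzuki–Miyaura coupling of F2 with 5 (Pd(OAc)2, tricyclohexylphosphine, K3PO4) with retention should give the cyclopropylmethanol F3. F3 has the benzyl group cis to the carbinol arm and the same configuration at the benzyl-bearing carbon as 9.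
- The operations of steps 5, 6 and 7 then give the aldehyde F4, the carbinol F5 and the ketone F6.
- F6 is submitted to step 8, where the two centres that differ from 14 are erased on ring opening to 16. The fallback comes back to the route at 18.

Step 9. Over-reduction may occur: hydrogenolysis of the ring C5–O1 benzylic bond once the 2,4-dihydroxyphenyl group is unmasked, or hydrogenation of the aryl ketone. The fallback sets out from 18 and is non-reductive: BCl3 with pentamethylbenzene as benzyl-cation scavenger in CH2Cl2 at −78 °C should cleave the five aryl benzyl ethers and come back to the route at 19. It makes no new compound (F0).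

Further compounds
F1 | step 8 | (3S)-1,4-bis[2,4-bis(benzyloxy)phenyl]-3-[4-(benzyloxy)benzyl]-2-{[4-(benzyloxy)phenyl](hydroxy)methyl}-4-iodobutan-1-one, mixture at the other three centres | O=C(c1ccc(OCc2ccccc2)cc1OCc1ccccc1)C(C(O)c1ccc(OCc2ccccc2)cc1)[C@H](Cc1ccc(OCc2ccccc2)cc1)C(I)c1ccc(OCc2ccccc2)cc1OCc1ccccc1
F2 | step 4 | (1R,5R,6R)-6-[2,4-bis(benzyloxy)phenyl]-2-butyl-3-oxa-2-borabicyclo[3.1.0]hexane | CCCCB1OC[C@H]2[C@H](c3ccc(OCc4ccccc4)cc3OCc3ccccc3)[C@@H]12
F3 | step 4 | [(1R,2R,3R)-2-[4-(benzyloxy)benzyl]-3-[2,4-bis(benzyloxy)phenyl]cyclopropyl]methanol | OC[C@@H]1[C@H](Cc2ccc(OCc3ccccc3)cc2)[C@H]1c1ccc(OCc2ccccc2)cc1OCc1ccccc1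
F4 | step 4 | (1R,2R,3R)-2-[4-(benzyloxy)benzyl]-3-[2,4-bis(benzyloxy)phenyl]cyclopropane-1-carbaldehyde | O=C[C@@H]1[C@H](Cc2ccc(OCc3ccccc3)cc2)[C@H]1c1ccc(OCc2ccccc2)cc1OCc1ccccc1
F5 | step 4 | [2,4-bis(benzyloxy)phenyl][(1R,2R,3R)-2-[4-(benzyloxy)benzyl]-3-[2,4-bis(benzyloxy)phenyl]cyclopropyl]methanol, both carbinol epimers | OC(c1ccc(OCc2ccccc2)cc1OCc1ccccc1)[C@@H]1[C@H](Cc2ccc(OCc3ccccc3)cc2)[C@H]1c1ccc(OCc2ccccc2)cc1OCc1ccccc1
F6 | step 4 | [2,4-bis(benzyloxy)phenyl][(1R,2R,3R)-2-[4-(benzyloxy)benzyl]-3-[2,4-bis(benzyloxy)phenyl]cyclopropyl]methanone | O=C(c1ccc(OCc2ccccc2)cc1OCc1ccccc1)[C@@H]1[C@H](Cc2ccc(OCc3ccccc3)cc2)[C@H]1c1ccc(OCc2ccccc2)cc1OCc1ccccc1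
F0 | step 9 | none | none
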